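Assumption 1: the SMILES is read as epicatechin-(4β→6)-catechin-(4α→6)-catechin (top unit 2R,3R with a 4β bond; middle and bottom units 2R,3S; middle unit with a 4α bond; both interflavan bonds 3,4-trans).
Assumption 2: the sense of induction of the hydrogenation catalyst in step 8 is taken by analogy with 2-arylcycloalkanones; if the first run gives the antipode, the mirror-image catalyst is used.

**Retrosynthetic overview**
1. Target ⇐ global hydrogenolysis of a fully O-benzylated, tetrabrominated trimer 23. The two C4–C6 bonds are cut as Lewis-acid Friedel–Crafts couplings (middle–bottom first, then top), with bromine caps at C8 forcing attack at C6.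
2. All three flavan units ⇐ one cis (2R,3R) flavan-3-ol 15; the two catechin-type units come from it by inversion at C3.
3. 15 ⇐ racemic flavan-3-one 14 by hydrogenation with dynamic kinetic resolution. Ring C of 14 ⇐ one-carbon ring expansion (1,2-aryl shift) of 2-arylbenzofuran-3(2H)-one 11 with TMSCHN2 (key step).
4. 11 ⇐ Friedel–Crafts closure of α-aryloxy arylacetic acid 10, made from phenol 4 (resorcinol, C–H borylation/oxidation) and mandelate 8 (catechol + glyoxylic acid).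
5. Ring order: rings A and B come from resorcinol and catechol; the five-membered furanone ring is closed first, then expanded to the six-membered ring C; the three units are joined last.

**Route**

Step 1
Reactants: 1 resorcinol
Product: 2 1,3-bis[(3,5-dimethylbenzyl)oxy]benzene
Conditions: 3,5-dimethylbenzyl bromide (2.2 equiv), K2CO3, DMF, 60 °C
Reagents that add atoms: 3,5-dimethylbenzyl bromide, Cc1cc(C)cc(CBr)c1
Why: Williamson ether synthesis; the 3,5-dimethylbenzyl group is a hydrogenolysable benzyl-type ether whose ring C–H bonds are all flanked by two substituents, so (unlike plain benzyl) it stays inert in the borylation of step 2.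

Step 2
Reactants: 2 1,3-bis[(3,5-dimethylbenzyl)oxy]benzene
Product: 4 3,5-bis[(3,5-dimethylbenzyl)oxy]phenol, via arylboronic pinacol ester 3 (not isolated)
Conditions: [Ir(OMe)(cod)]2 (1.5 mol %), dtbpy (3 mol %), B2pin2, THF, 80 °C; then H2O2, NaOH, THF–H2O, 0 °C
Reagents that add atoms: bis(pinacolato)diboron, CC1(C)OB(OC1(C)C)B1OC(C)(C)C(C)(C)O1 (boron of 3); hydrogen peroxide, OO (oxygen of 4)
Why: Sterically controlled Hartwig–Miyaura C–H borylation reacts only at C5, the one C–H with no ortho substituent, and oxidation of the C–B bond gives the 1,3,5-trioxygenated ring A with a single free OH.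

Step 3
Reactants: 5 catechol; 6 glyoxylic acid
Product: 7 (RS)-2-(3,4-dihydroxyphenyl)-2-hydroxyacetic acid (3,4-dihydroxymandelic acid)
Conditions: NaOH, H2O, N2, rt; then HCl to pH 2
Reagents that add atoms: none
Why: Base-mediated electrophilic aromatic hydroxyalkylation of the catecholate by glyoxylate para to one OH (the vanillin-type mandelic acid condensation); the new centre is racemic and is reset later.

Step 4
Reactants: 7 (RS)-3,4-dihydroxymandelic acid
Product: 8 benzyl (RS)-2-[3,4-bis(benzyloxy)phenyl]-2-hydroxyacetate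
Conditions: BnBr (3.3 equiv), K2CO3, DMF, rt
Reagents that add atoms: benzyl bromide, BrCc1ccccc1
Why: Williamson O-alkylation; K2CO3 deprotonates only the two phenols and the carboxylic acid, so the secondary alcohol stays free.

Step 5
Reactants: 4 3,5-bis[(3,5-dimethylbenzyl)oxy]phenol; 8 benzyl (RS)-2-[3,4-bis(benzyloxy)phenyl]-2-hydroxyacetate
Product: 10 (RS)-2-[3,4-bis(benzyloxy)phenyl]-2-{3,5-bis[(3,5-dimethylbenzyl)oxy]phenoxy}acetic acid, via Mitsunobu ether ester 9 (not isolated)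
Conditions: PPh3, DIAD, THF, 0 °C to rt; then LiOH, H2O–MeOH, rt; HCl work-up
Reagents that add atoms: lithium hydroxide, [Li+].[OH-]
Why: Mitsunobu etherification of the α-hydroxy ester by phenol 4 (SN2 at a carbon with no β-hydrogen, the ester suppressing ionisation) forms the future O1–C2 bond, and saponification lets the acid be extracted away from the phosphine oxide.

Step 6
Reactants: 10 (RS)-2-[3,4-bis(benzyloxy)phenyl]-2-{3,5-bis[(3,5-dimethylbenzyl)oxy]phenoxy}acetic acid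
Product: 11 (RS)-2-[3,4-bis(benzyloxy)phenyl]-4,6-bis[(3,5-dimethylbenzyl)oxy]benzofuran-3(2H)-one
Conditions: (CF3CO)2O, CH2Cl2, 0 °C to rt
Reagents that add atoms: none
Why: Intramolecular Friedel–Crafts acylation through the mixed trifluoroacetic anhydride onto the strongly activated ortho position (the two ortho positions are equivalent), closing the five-membered ring.

Step 7
Reactants: 11 (RS)-2-[3,4-bis(benzyloxy)phenyl]-4,6-bis[(3,5-dimethylbenzyl)oxy]benzofuran-3(2H)-one; 12 trimethylsilyldiazomethane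
Product: 14 (RS)-2-[3,4-bis(benzyloxy)phenyl]-5,7-bis[(3,5-dimethylbenzyl)oxy]chroman-3-one, via 4-silyl ketone 13 (not isolated)
Conditions: Sc(OTf)3 (10 mol %), CH2Cl2, −20 °C to rt; then 1 M HCl, THF, rt
Reagents that add atoms: none
Why: Proposed new method: Sc(OTf)3-catalysed diazoalkane ring expansion (Tiffeneau–Demjanov/semipinacol type) of a 2-arylbenzofuran-3(2H)-one, in which TMSCHN2 adds to the Lewis-acid-bound C3 carbonyl, the 2,4,6-trioxygenated aryl carbon C3a (a far better migrating group than the O- and aryl-substituted C2) shifts to the diazonium carbon with loss of N2 to give the six-membered β-ketosilane 13, whose bulky silyl group blocks a second insertion and is removed by acid; the closest known reactions are the Lewis-acid/TMSCHN2 homologations of 1-indanone and 1-tetralone to 2-tetralone and 2-benzosuberone by aryl migration; C2 of 14 is racemic and is set in step 8.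

Step 8
Reactants: 14 (RS)-2-[3,4-bis(benzyloxy)phenyl]-5,7-bis[(3,5-dimethylbenzyl)oxy]chroman-3-one
Product: 15 (2R,3R)-2-[3,4-bis(benzyloxy)phenyl]-5,7-bis[(3,5-dimethylbenzyl)oxy]chroman-3-ol
Conditions: RuCl2[(S)-xylbinap][(S)-daipen] (1 mol %), t-BuOK (0.2 equiv), H2 (20 atm), i-PrOH–toluene, 25 °C
Reagents that add atoms: none
Why: Noyori asymmetric hydrogenation with dynamic kinetic resolution of an α-aryl cyclic ketone: t-BuOK racemises C2 through the enolate, and the catalyst reduces the (2R)-ketone faster and from the face opposite the 2-aryl group, setting C2 (R) and C3 (R, 2,3-cis) together.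

Step 9
Reactants: 15 (2R,3R)-2-[3,4-bis(benzyloxy)phenyl]-5,7-bis[(3,5-dimethylbenzyl)oxy]chroman-3-ol
Product: 16 (2R,3R,4S)-2-[3,4-bis(benzyloxy)phenyl]-5,7-bis[(3,5-dimethylbenzyl)oxy]-4-(2-ethoxyethoxy)chroman-3-ol
Conditions: DDQ (2 equiv), 2-ethoxyethanol, CH2Cl2, rt
Reagents that add atoms: 2-ethoxyethanol, CCOCCO
Why: DDQ benzylic oxidation (hydride abstraction at C4 to the ring A-stabilised cation) with trapping by the alcohol on the face opposite the 2-aryl group; C4 here is only a leaving-group centre.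

Step 10
Reactants: 16 (2R,3R,4S)-2-[3,4-bis(benzyloxy)phenyl]-5,7-bis[(3,5-dimethylbenzyl)oxy]-4-(2-ethoxyethoxy)chroman-3-ol
Product: 17 (2R,3R,4S)-2-[3,4-bis(benzyloxy)phenyl]-6,8-dibromo-5,7-bis[(3,5-dimethylbenzyl)oxy]-4-(2-ethoxyethoxy)chroman-3-ol
Conditions: NBS (2.2 equiv), CH2Cl2, −40 to 0 °C
Reagents that add atoms: N-bromosuccinimide, O=C1CCC(=O)N1Br
Why: Electrophilic aromatic bromination of both free ring A positions (halo-capping), so the top unit can act only as electrophile and cannot self-condense.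

Step 11
Reactants: 15 (2R,3R)-2-[3,4-bis(benzyloxy)phenyl]-5,7-bis[(3,5-dimethylbenzyl)oxy]chroman-3-ol
Product: 18 (2R,3R)-2-[3,4-bis(benzyloxy)phenyl]-8-bromo-5,7-bis[(3,5-dimethylbenzyl)oxy]chroman-3-ol
Conditions: NBS (1.0 equiv), CH2Cl2, −78 to −40 °C
Reagents that add atoms: N-bromosuccinimide, O=C1CCC(=O)N1Br
Why: Electrophilic aromatic bromination; C8 is the more reactive ring A position of 5,7-di-O-alkyl flavan-3-ols, so one equivalent gives the 8-bromide that later blocks C8 and leaves C6 as the only nucleophilic site.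

Step 12
Reactants: 18 (2R,3R)-2-[3,4-bis(benzyloxy)phenyl]-8-bromo-5,7-bis[(3,5-dimethylbenzyl)oxy]chroman-3-ol
Product: 20 (2R,3S)-2-[3,4-bis(benzyloxy)phenyl]-8-bromo-5,7-bis[(3,5-dimethylbenzyl)oxy]chroman-3-ol, via inverted 4-nitrobenzoate 19 (not isolated)
Conditions: 4-O2NC6H4CO2H, PPh3, DIAD, toluene, 0 °C to rt; then K2CO3 (cat.), MeOH–THF, rt
Reagents that add atoms: 4-nitrobenzoic acid, OC(=O)c1ccc(cc1)[N+](=O)[O-]
Why: Mitsunobu inversion: SN2 displacement of the axial C3 oxyphosphonium (the 2-aryl group is gauche, so no aryl participation) inverts C3 to S (2,3-trans, catechin type), and transesterification frees the alcohol.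

Step 13
Reactants: 20 (2R,3S)-2-[3,4-bis(benzyloxy)phenyl]-8-bromo-5,7-bis[(3,5-dimethylbenzyl)oxy]chroman-3-ol
Product: 21 (2R,3S,4S)-2-[3,4-bis(benzyloxy)phenyl]-8-bromo-5,7-bis[(3,5-dimethylbenzyl)oxy]-4-(2-ethoxyethoxy)chroman-3-ol
Conditions: DDQ (2 equiv), 2-ethoxyethanol, CH2Cl2, rt
Reagents that add atoms: 2-ethoxyethanol, CCOCCO
Why: DDQ benzylic oxidation at C4 with alcohol trapping, as in step 9; the C4 configuration is lost on ionisation in step 14.

Step 14
Reactants: 21 (2R,3S,4S)-2-[3,4-bis(benzyloxy)phenyl]-8-bromo-5,7-bis[(3,5-dimethylbenzyl)oxy]-4-(2-ethoxyethoxy)chroman-3-ol; 20 (2R,3S)-2-[3,4-bis(benzyloxy)phenyl]-8-bromo-5,7-bis[(3,5-dimethylbenzyl)oxy]chroman-3-ol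
Product: 22 protected dimer 8-bromocatechin-(4α→6)-8-bromocatechin (each unit 5,7-di-O-(3,5-dimethylbenzyl) and 3',4'-di-O-benzyl; both 3-OH free)
Conditions: TMSOTf (0.5 equiv), 20 (3 equiv), CH2Cl2, −78 to −40 °C
Reagents that add atoms: none
Why: Lewis-acid SN1 Friedel–Crafts alkylation (halo-capping strategy): the flavan-4-yl cation from 21 is attacked by C6 of 20 (C8 blocked by bromine) on the face anti to the C3–OH, giving the 3,4-trans (4α) bond; excess 20 outcompetes self-condensation of 21.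

Step 15
Reactants: 17 (2R,3R,4S)-2-[3,4-bis(benzyloxy)phenyl]-6,8-dibromo-5,7-bis[(3,5-dimethylbenzyl)oxy]-4-(2-ethoxyethoxy)chroman-3-ol; 22 protected dimer 8-bromocatechin-(4α→6)-8-bromocatechin
Product: 23 protected trimer 6,8-dibromoepicatechin-(4β→6)-8-bromocatechin-(4α→6)-8-bromocatechin (each unit 5,7-di-O-(3,5-dimethylbenzyl) and 3',4'-di-O-benzyl; all 3-OH free)
Conditions: TMSOTf (1 equiv), 17 (2 equiv), CH2Cl2, −78 to −20 °C
Reagents that add atoms: none
Why: Same Friedel–Crafts coupling: the only unsubstituted nucleophilic ring A carbon in either partner is C6 of the middle unit of 22, and it attacks the epicatechin-type cation anti to both the C3–OH and the 2-aryl group, giving the 4β (3,4-trans) bond.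

Step 16
Reactants: 23 protected trimer
Product: 24 epicatechin-(4β→6)-catechin-(4α→6)-catechin (CNP0163146.4)
Conditions: H2 (1 atm), Pd(OH)2/C, NaOAc, THF–MeOH–H2O, rt
Reagents that add atoms: none
Why: Hydrogenolysis of the twelve benzylic ethers and hydrodebromination of the four aryl bromides in one operation; NaOAc buffers the HBr so the acid-labile interflavan bonds survive, and no stereocentre is touched.

**Compound list**
1 | resorcinol | Oc1cccc(O)c1 | starting material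
2 | 1,3-bis[(3,5-dimethylbenzyl)oxy]benzene | Cc1cc(C)cc(c1)COc1cccc(OCc2cc(C)cc(C)c2)c1 | intermediate
3 | 2-{3,5-bis[(3,5-dimethylbenzyl)oxy]phenyl}-4,4,5,5-tetramethyl-1,3,2-dioxaborolane | Cc1cc(C)cc(c1)COc1cc(OCc2cc(C)cc(C)c2)cc(c1)B1OC(C)(C)C(C)(C)O1 | intermediate
4 | 3,5-bis[(3,5-dimethylbenzyl)oxy]phenol | Cc1cc(C)cc(c1)COc1cc(O)cc(OCc2cc(C)cc(C)c2)c1 | intermediate
5 | catechol | Oc1ccccc1O | starting material
6 | glyoxylic acid | O=CC(=O)O | starting material
7 | (RS)-2-(3,4-dihydroxyphenyl)-2-hydroxyacetic acid | OC(C(=O)O)c1ccc(O)c(O)c1 | intermediate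
8 | benzyl (RS)-2-[3,4-bis(benzyloxy)phenyl]-2-hydroxyacetate | OC(C(=O)OCc1ccccc1)c1ccc(OCc2ccccc2)c(OCc2ccccc2)c1 | intermediate
9 | benzyl (RS)-2-[3,4-bis(benzyloxy)phenyl]-2-{3,5-bis[(3,5-dimethylbenzyl)oxy]phenoxy}acetate | O=C(OCc1ccccc1)C(Oc1cc(OCc2cc(C)cc(C)c2)cc(OCc2cc(C)cc(C)c2)c1)c1ccc(OCc2ccccc2)c(OCc2ccccc2)c1 | intermediate
10 | (RS)-2-[3,4-bis(benzyloxy)phenyl]-2-{3,5-bis[(3,5-dimethylbenzyl)oxy]phenoxy}acetic acid | OC(=O)C(Oc1cc(OCc2cc(C)cc(C)c2)cc(OCc2cc(C)cc(C)c2)c1)c1ccc(OCc2ccccc2)c(OCc2ccccc2)c1 | intermediate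
11 | (RS)-2-[3,4-bis(benzyloxy)phenyl]-4,6-bis[(3,5-dimethylbenzyl)oxy]benzofuran-3(2H)-one | O=C1C(Oc2cc(OCc3cc(C)cc(C)c3)cc(OCc3cc(C)cc(C)c3)c12)c1ccc(OCc2ccccc2)c(OCc2ccccc2)c1 | intermediate
12 | trimethylsilyldiazomethane | C[Si](C)(C)C=[N+]=[N-] | starting material
13 | 2-[3,4-bis(benzyloxy)phenyl]-5,7-bis[(3,5-dimethylbenzyl)oxy]-4-(trimethylsilyl)chroman-3-one (stereoisomer mixture) | C[Si](C)(C)C1C(=O)C(Oc2cc(OCc3cc(C)cc(C)c3)cc(OCc3cc(C)cc(C)c3)c12)c1ccc(OCc2ccccc2)c(OCc2ccccc2)c1 | intermediate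
14 | (RS)-2-[3,4-bis(benzyloxy)phenyl]-5,7-bis[(3,5-dimethylbenzyl)oxy]chroman-3-one | O=C1Cc2c(OCc3cc(C)cc(C)c3)cc(OCc3cc(C)cc(C)c3)cc2OC1c1ccc(OCc2ccccc2)c(OCc2ccccc2)c1 | intermediate
15 | (2R,3R)-2-[3,4-bis(benzyloxy)phenyl]-5,7-bis[(3,5-dimethylbenzyl)oxy]chroman-3-ol | Cc1cc(C)cc(c1)COc1cc(OCc2cc(C)cc(C)c2)c2c(c1)O[C@H](c1ccc(OCc3ccccc3)c(OCc3ccccc3)c1)[C@H](O)C2 | intermediate
16 | (2R,3R,4S)-2-[3,4-bis(benzyloxy)phenyl]-5,7-bis[(3,5-dimethylbenzyl)oxy]-4-(2-ethoxyethoxy)chroman-3-ol | Cc1cc(C)cc(c1)COc1cc(OCc2cc(C)cc(C)c2)c2c(c1)O[C@H](c1ccc(OCc3ccccc3)c(OCc3ccccc3)c1)[C@H](O)[C@H]2OCCOCC | intermediate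
17 | (2R,3R,4S)-2-[3,4-bis(benzyloxy)phenyl]-6,8-dibromo-5,7-bis[(3,5-dimethylbenzyl)oxy]-4-(2-ethoxyethoxy)chroman-3-ol | Cc1cc(C)cc(c1)COc1c(Br)c(OCc2cc(C)cc(C)c2)c2c(c1Br)O[C@H](c1ccc(OCc3ccccc3)c(OCc3ccccc3)c1)[C@H](O)[C@H]2OCCOCC | intermediate
18 | (2R,3R)-2-[3,4-bis(benzyloxy)phenyl]-8-bromo-5,7-bis[(3,5-dimethylbenzyl)oxy]chroman-3-ol | Cc1cc(C)cc(c1)COc1cc(OCc2cc(C)cc(C)c2)c2c(c1Br)O[C@H](c1ccc(OCc3ccccc3)c(OCc3ccccc3)c1)[C@H](O)C2 | intermediate
19 | (2R,3S)-2-[3,4-bis(benzyloxy)phenyl]-8-bromo-5,7-bis[(3,5-dimethylbenzyl)oxy]chroman-3-yl 4-nitrobenzoate | Cc1cc(C)cc(c1)COc1cc(OCc2cc(C)cc(C)c2)c2c(c1Br)O[C@H](c1ccc(OCc3ccccc3)c(OCc3ccccc3)c1)[C@@H](OC(=O)c1ccc(cc1)[N+](=O)[O-])C2 | intermediate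
20 | (2R,3S)-2-[3,4-bis(benzyloxy)phenyl]-8-bromo-5,7-bis[(3,5-dimethylbenzyl)oxy]chroman-3-ol | Cc1cc(C)cc(c1)COc1cc(OCc2cc(C)cc(C)c2)c2c(c1Br)O[C@H](c1ccc(OCc3ccccc3)c(OCc3ccccc3)c1)[C@@H](O)C2 | intermediate
21 | (2R,3S,4S)-2-[3,4-bis(benzyloxy)phenyl]-8-bromo-5,7-bis[(3,5-dimethylbenzyl)oxy]-4-(2-ethoxyethoxy)chroman-3-ol | Cc1cc(C)cc(c1)COc1cc(OCc2cc(C)cc(C)c2)c2c(c1Br)O[C@H](c1ccc(OCc3ccccc3)c(OCc3ccccc3)c1)[C@@H](O)[C@H]2OCCOCC | intermediate
22 | protected dimer: 8-bromocatechin-(4α→6)-8-bromocatechin, each unit 5,7-di-O-(3,5-dimethylbenzyl) and 3',4'-di-O-benzyl, both units (2R,3S), interflavan bond 3,4-trans | Cc1cc(C)cc(c1)COc1cc(OCc2cc(C)cc(C)c2)c2c(c1Br)O[C@H](c1ccc(OCc3ccccc3)c(OCc3ccccc3)c1)[C@@H](O)[C@@H]2c1c(OCc2cc(C)cc(C)c2)c(Br)c2O[C@H](c3ccc(OCc4ccccc4)c(OCc4ccccc4)c3)[C@@H](O)Cc2c1OCc1cc(C)cc(C)c1 | intermediate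
23 | protected trimer: 6,8-dibromoepicatechin-(4β→6)-8-bromocatechin-(4α→6)-8-bromocatechin, each unit 5,7-di-O-(3,5-dimethylbenzyl) and 3',4'-di-O-benzyl, top unit (2R,3R), middle and bottom units (2R,3S), both interflavan bonds 3,4-trans | Cc1cc(C)cc(c1)COc1c(Br)c(OCc2cc(C)cc(C)c2)c2c(c1Br)O[C@H](c1ccc(OCc3ccccc3)c(OCc3ccccc3)c1)[C@H](O)[C@H]2c1c(OCc2cc(C)cc(C)c2)c(Br)c2O[C@H](c3ccc(OCc4ccccc4)c(OCc4ccccc4)c3)[C@@H](O)[C@H](c5c(OCc6cc(C)cc(C)c6)c(Br)c6O[C@H](c7ccc(OCc8ccccc8)c(OCc8ccccc8)c7)[C@@H](O)Cc6c5OCc5cc(C)cc(C)c5)c2c1OCc1cc(C)cc(C)c1 | intermediate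
24 | epicatechin-(4β→6)-catechin-(4α→6)-catechin (CNP0163146.4) | Oc1cc(O)c2c(c1)O[C@H](c1ccc(O)c(O)c1)[C@H](O)[C@H]2c1c(O)cc2c(c1O)[C@@H](c1c(O)cc3c(c1O)C[C@H](O)[C@@H](c1ccc(O)c(O)c1)O3)[C@H](O)[C@@H](c1ccc(O)c(O)c1)O2 | target

**Step count**
Total steps: 16. Longest linear sequence: 12 steps (1, 2, 5, 6, 7, 8, 11, 12, 13, 14, 15, 16).

**Three steps most likely to fail**

Step 7 (proposed ring expansion). The carbonyl of 11 is a deactivated, enolisable 2,4,6-trioxyaryl ketone; it may enolise instead of adding TMSCHN2, C2 may migrate instead of C3a (giving the flavanone), or a second insertion may occur. Fallback by known chemistry, setting out from acid 10 and returning at ketone 14: 10 is converted with (COCl)2 and catalytic DMF at −20 °C into the acid chloride F1, which is added at once to excess CH2N2 in Et2O to give the α-diazoketone F2 (first stage of an Arndt–Eistert sequence). CF3CO2H in CH2Cl2 at 0 °C (or Rh2(OAc)4) then effects the known intramolecular aromatic alkylation of aryloxymethyl diazomethyl ketones onto the activated ortho position, closing ring C directly as chroman-3-one 14. Steps 6 and 7 are bypassed.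

Step 8 (hydrogenation with dynamic kinetic resolution). The ketone has no aryl group on the carbonyl carbon, so face discrimination rests on the 2-aryl group alone, and the base may prefer the unproductive C4 enolate. Fallback, setting out from 14 and returning at 15: LiBH(s-Bu)3 in THF at −78 °C (the established cis-selective reduction of flavan-3-ones) gives the racemic cis alcohol, that is 15 together with its (2S,3S) antipode F3. The two are separated by preparative chiral chromatography, and F3 is re-oxidised with Dess–Martin periodinane to 14, which racemises with base and is recycled.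

Step 12 (Mitsunobu inversion at C3). The axial oxyphosphonium has anti-periplanar hydrogens at C4, so E2 elimination to the flav-3-ene may win over substitution. Fallback, setting out from 18 and returning at 20, uses that elimination deliberately: MsCl and Et3N give the mesylate F4, DBU in toluene gives the 2H-chromene (flav-3-ene) F5 with C2 untouched, and BH3·THF followed by H2O2/NaOH hydroborates the styrene-type double bond with boron at C3 on the face opposite the 2-aryl group (the known route from flav-3-enes to 2,3-trans-flavan-3-ols), giving 20.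

**Further compounds**
F1 | step 7 | (RS)-2-[3,4-bis(benzyloxy)phenyl]-2-{3,5-bis[(3,5-dimethylbenzyl)oxy]phenoxy}acetyl chloride | ClC(=O)C(Oc1cc(OCc2cc(C)cc(C)c2)cc(OCc2cc(C)cc(C)c2)c1)c1ccc(OCc2ccccc2)c(OCc2ccccc2)c1
F2 | step 7 | (RS)-1-[3,4-bis(benzyloxy)phenyl]-1-{3,5-bis[(3,5-dimethylbenzyl)oxy]phenoxy}-3-diazopropan-2-one | [N-]=[N+]=CC(=O)C(Oc1cc(OCc2cc(C)cc(C)c2)cc(OCc2cc(C)cc(C)c2)c1)c1ccc(OCc2ccccc2)c(OCc2ccccc2)c1
F3 | step 8 | (2S,3S)-2-[3,4-bis(benzyloxy)phenyl]-5,7-bis[(3,5-dimethylbenzyl)oxy]chroman-3-ol (antipode of 15) | Cc1cc(C)cc(c1)COc1cc(OCc2cc(C)cc(C)c2)c2c(c1)O[C@@H](c1ccc(OCc3ccccc3)c(OCc3ccccc3)c1)[C@@H](O)C2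
F4 | step 12 | (2R,3R)-2-[3,4-bis(benzyloxy)phenyl]-8-bromo-5,7-bis[(3,5-dimethylbenzyl)oxy]chroman-3-yl methanesulfonate | Cc1cc(C)cc(c1)COc1cc(OCc2cc(C)cc(C)c2)c2c(c1Br)O[C@H](c1ccc(OCc3ccccc3)c(OCc3ccccc3)c1)[C@H](OS(C)(=O)=O)C2
F5 | step 12 | (S)-2-[3,4-bis(benzyloxy)phenyl]-8-bromo-5,7-bis[(3,5-dimethylbenzyl)oxy]-2H-chromene (C2 spatially unchanged from 18; the descriptor changes by priority) | Cc1cc(C)cc(c1)COc1cc(OCc2cc(C)cc(C)c2)c2c(c1Br)O[C@H](c1ccc(OCc3ccccc3)c(OCc3ccccc3)c1)C=C2
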